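**Retrosynthetic overview**
1. Target ⇐ its phenol acetate ⇐ the C8=C9 alkene: the oxirane goes on last, delivered by the free 6α‑OH, and the phenol is unmasked at the end.
2. Tertiary vanillate, 6‑OH and the five‑membered ring ⇐ a monocyclic cis‑epoxide (homoprenyl chain syn to the oxirane) plus an aroyl triflate. One cationic cascade does this: epoxide opening by the side‑chain alkene (farnesyl C6–C10 bond), 1,2‑H shift, capture of the C4 cation by the C6 ester, kinetic hydrolysis.
3. Epoxide ⇐ α‑quaternary cyclohept‑4‑enone by α‑bromination, catalyst‑controlled reduction and closure.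
4. Cycloheptenone ⇐ (3S,6E)‑nerolidol by bromoetherification, then dehydrobromination/Claisen ring expansion (farnesyl C1–C7 bond).
5. Ring order: seven‑membered carbocycle (step 2), five‑membered carbocycle (step 6), oxirane (step 7).

Assumption: natural (+)‑(3S,6E)‑nerolidol of high ee is commercial; bicyclic compounds use daucane numbering (C1 = ring‑fusion C–CH3, C4 = C–iPr, C5 = ring‑fusion CH, C6 = CH–O, C8/C9 = alkene or oxirane).

**Route**

Step 1
Reactants: 1 (3S,6E)-nerolidol
Product: 2 (2R,5S)-2-[(2S)-2-bromo-6-methylhept-5-en-2-yl]-5-ethenyl-5-methyloxolane (plus its 2S/2'R diastereomer)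
Conditions: NBS, CH2Cl2, −20 → 0 °C, dark
Reagents that add atoms: N-bromosuccinimide, O=C1CCC(=O)N1Br
Why: 5‑exo bromoetherification, in which the tertiary OH traps the 6,7‑bromonium ion irreversibly while the 10,11‑bromonium ion has no internal nucleophile; anti addition across the E‑alkene fixes the C2/C2' relative configuration in both diastereomers, and both converge in step 2.

Step 2
Reactants: 2 (2R,5S)-2-[(2S)-2-bromo-6-methylhept-5-en-2-yl]-5-ethenyl-5-methyloxolane
Product: 4 (2R)-2,5-dimethyl-2-(4-methylpent-3-en-1-yl)cyclohept-4-en-1-one, via enol ether 3 (not isolated)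
Conditions: 2,4,6-collidine, 170 °C, sealed tube
Reagents that add atoms: none
Why: Dehydrobromination toward the ring carbon gives the (E)‑2‑alkylidene‑5‑vinyloxolane, which undergoes Claisen rearrangement with ring expansion (the linalool → karahanaenone reaction type), forming the farnesyl C1–C7 bond; the vinyl terminus adds to the enol‑ether face it sits on, so the 5S centre is relayed to the new quaternary carbon (2R), and any leakage through E/Z scrambling is removed in step 4.

Step 3
Reactants: 4 (2R)-2,5-dimethyl-2-(4-methylpent-3-en-1-yl)cyclohept-4-en-1-one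
Product: 6 (2R,7RS)-7-bromo-2,5-dimethyl-2-(4-methylpent-3-en-1-yl)cyclohept-4-en-1-one, via silyl enol ether 5 (not isolated)
Conditions: LiHMDS, TMSCl, THF, −78 °C; then NBS, −78 → 0 °C
Reagents that add atoms: N-bromosuccinimide, O=C1CCC(=O)N1Br
Why: The ketone has only one enolisable α‑carbon, so silyl enol ether formation and its bromination (faster than attack on the trisubstituted alkenes) are regiospecific; the C7 bromide epimers are both used in step 4.

Step 4
Reactants: 6 (2R,7RS)-7-bromo-2,5-dimethyl-2-(4-methylpent-3-en-1-yl)cyclohept-4-en-1-one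
Product: 9 (1S,6R,7R)-3,6-dimethyl-6-(4-methylpent-3-en-1-yl)-8-oxabicyclo[5.1.0]oct-3-ene, via bromohydrins 7 (not isolated), via iodohydrin 8 (not isolated)
Conditions: (R)-Me-CBS (0.3 equiv), catecholborane, toluene, −40 °C; then MeOH, K2CO3, NaI (0.2 equiv), 40 °C
Reagents that add atoms: none
Why: CBS reduction in which the catalyst chooses the carbonyl face (quaternary carbon = large group, so (R)‑CBS gives the 1R alcohol from either bromide epimer), then Williamson closure of the trans‑bromohydrin and Finkelstein inversion/closure of the cis‑bromohydrin, places both oxirane carbons syn to the homoprenyl chain; any ketone with the wrong quaternary configuration becomes a diastereomeric epoxide that is separated after step 6.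

Step 5
Reactants: 10 4-(acetyloxy)-3-methoxybenzoic acid
Product: 11 4-(acetyloxy)-3-methoxybenzoyl chloride
Conditions: (COCl)2, cat. DMF, CH2Cl2, 0 °C → rt
Reagents that add atoms: oxalyl chloride, O=C(Cl)C(Cl)=O
Why: Standard Vilsmeier‑type acid chloride formation; the aryl acetate is inert.

Step 6
Reactants: 9 (1S,6R,7R)-3,6-dimethyl-6-(4-methylpent-3-en-1-yl)-8-oxabicyclo[5.1.0]oct-3-ene; 11 4-(acetyloxy)-3-methoxybenzoyl chloride
Product: 14 (3R,3aS,4S,8aR)-4-hydroxy-6,8a-dimethyl-3-(propan-2-yl)-1,2,3,3a,4,5,8,8a-octahydroazulen-3-yl 4-(acetyloxy)-3-methoxybenzoate, via aroyl triflate 12 (not isolated), via dioxanylium triflate 13 (not isolated)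
Conditions: 11, AgOTf, CH2Cl2, 0 °C; then 2,6-di-tert-butyl-4-methylpyridine (0.3 equiv), 9, −78 → −40 °C; then THF/aq. NaHCO3, −40 → 0 °C
Reagents that add atoms: water, O
Why: Proposed new method: the aroyl triflate O‑acylates the epoxide, and the O‑acyloxiranium ion is opened at C5 anti by the side‑chain alkene (5‑exo, SN2‑like), so the syn epoxide enforces the trans ring fusion (5α‑H) and leaves C6–O α; the C11 cation then takes the biosynthetic 1,2‑hydride shift because only the ring C4 cation can be trapped by the C6 ester carbonyl in a six‑membered 1,3‑dioxan‑2‑ylium ring, which sets C4–O cis to C6 (4β), and kinetic hydrolysis expels the less hindered secondary oxygen to leave the acyl group on the tertiary one; closest known chemistry is Lewis‑acid epoxide‑initiated cation–olefin cyclisation, acyl‑triflate cleavage of cyclic ethers, neighbouring‑ester capture of carbocations and orthoester/acyloxonium hydrolysis to the more hindered ester.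

Step 7
Reactants: 14 (3R,3aS,4S,8aR)-4-hydroxy-6,8a-dimethyl-3-(propan-2-yl)-1,2,3,3a,4,5,8,8a-octahydroazulen-3-yl 4-(acetyloxy)-3-methoxybenzoate
Product: 15 (1R,4R,5S,6S,8R,9S)-8,9-epoxy-6-hydroxydaucan-4-yl 4-(acetyloxy)-3-methoxybenzoate
Conditions: VO(acac)2 (5 mol %), t-BuOOH, CH2Cl2, 0 °C → rt
Reagents that add atoms: tert-butyl hydroperoxide, CC(C)(C)OO
Why: Vanadium‑catalysed hydroxyl‑directed epoxidation delivers oxygen to the only remaining alkene from the face of the homoallylic 6α‑OH, which is also the face opposite the angular methyl, giving the 8α,9α‑oxirane (8R,9S) under neutral conditions that do not move the tertiary ester.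

Step 8
Reactants: 15 (1R,4R,5S,6S,8R,9S)-8,9-epoxy-6-hydroxydaucan-4-yl 4-(acetyloxy)-3-methoxybenzoate
Product: 16 (1R,4R,5S,6S,8R,9S)-8,9-epoxy-6-hydroxydaucan-4-yl 4-hydroxy-3-methoxybenzoate
Conditions: N2H4·AcOH, DMF, 0 °C → rt
Reagents that add atoms: none
Why: Buffered hydrazinolysis cleaves the activated aryl acetate far faster than the hindered tertiary aroyl ester and is mild enough to spare the oxirane and avoid 4→6 acyl migration; no stereocentre is touched.

**Compound list**
1 | (3S,6E)-nerolidol, (3S,6E)-3,7,11-trimethyldodeca-1,6,10-trien-3-ol | C=C[C@@](C)(O)CC/C=C(\C)CCC=C(C)C | starting material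
2 | (2R,5S)-2-[(2S)-2-bromo-6-methylhept-5-en-2-yl]-5-ethenyl-5-methyloxolane (formed with its (2S,5S)/(2'R) diastereomer; both give 3) | C=C[C@]1(C)CC[C@@H](O1)[C@@](C)(Br)CCC=C(C)C | intermediate
3 | (2E,5S)-5-ethenyl-5-methyl-2-(6-methylhept-5-en-2-ylidene)oxolane (not isolated) | C=C[C@]1(C)CC/C(O1)=C(/C)CCC=C(C)C | intermediate
4 | (2R)-2,5-dimethyl-2-(4-methylpent-3-en-1-yl)cyclohept-4-en-1-one | O=C1CCC(C)=CC[C@@]1(C)CCC=C(C)C | intermediate
5 | trimethyl{[(7R)-4,7-dimethyl-7-(4-methylpent-3-en-1-yl)cyclohepta-1,4-dien-1-yl]oxy}silane (not isolated) | C[Si](C)(C)OC1=CCC(C)=CC[C@@]1(C)CCC=C(C)C | intermediate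
6 | (2R,7RS)-7-bromo-2,5-dimethyl-2-(4-methylpent-3-en-1-yl)cyclohept-4-en-1-one | O=C1C(Br)CC(C)=CC[C@@]1(C)CCC=C(C)C | intermediate
7 | (1R,2R,7RS)-7-bromo-2,5-dimethyl-2-(4-methylpent-3-en-1-yl)cyclohept-4-en-1-ol (not isolated) | O[C@H]1C(Br)CC(C)=CC[C@@]1(C)CCC=C(C)C | intermediate
8 | (1R,2R,7R)-7-iodo-2,5-dimethyl-2-(4-methylpent-3-en-1-yl)cyclohept-4-en-1-ol (not isolated) | O[C@H]1[C@H](I)CC(C)=CC[C@@]1(C)CCC=C(C)C | intermediate
9 | (1S,6R,7R)-3,6-dimethyl-6-(4-methylpent-3-en-1-yl)-8-oxabicyclo[5.1.0]oct-3-ene | CC1=CC[C@@](C)(CCC=C(C)C)[C@H]2O[C@H]2C1 | intermediate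
10 | 4-(acetyloxy)-3-methoxybenzoic acid | CC(=O)Oc1ccc(cc1OC)C(=O)O | starting material
11 | 4-(acetyloxy)-3-methoxybenzoyl chloride | CC(=O)Oc1ccc(cc1OC)C(Cl)=O | intermediate
12 | 4-(acetyloxy)-3-methoxybenzoyl trifluoromethanesulfonate (not isolated) | CC(=O)Oc1ccc(cc1OC)C(=O)OS(=O)(=O)C(F)(F)F | intermediate
13 | 2-[4-(acetyloxy)-3-methoxyphenyl]-1,3-dioxan-2-ylium bridging O4 and O6 of (1R,4R,5S,6S)-dauc-8-ene-4,6-diol, triflate salt (not isolated) | COc1cc([C+]5O[C@@]2(C(C)C)CC[C@]3(C)CC=C(C)C[C@H](O5)[C@H]32)ccc1OC(C)=O.[O-]S(=O)(=O)C(F)(F)F | intermediate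
14 | (3R,3aS,4S,8aR)-4-hydroxy-6,8a-dimethyl-3-(propan-2-yl)-1,2,3,3a,4,5,8,8a-octahydroazulen-3-yl 4-(acetyloxy)-3-methoxybenzoate, i.e. (1R,4R,5S,6S)-6-hydroxydauc-8-en-4-yl ester | COc1cc(C(=O)O[C@@]2(C(C)C)CC[C@]3(C)CC=C(C)C[C@H](O)[C@H]32)ccc1OC(C)=O | intermediate
15 | (1R,4R,5S,6S,8R,9S)-8,9-epoxy-6-hydroxydaucan-4-yl 4-(acetyloxy)-3-methoxybenzoate | COc1cc(C(=O)O[C@@]2(C(C)C)CC[C@]3(C)C[C@@H]4O[C@]4(C)C[C@H](O)[C@H]32)ccc1OC(C)=O | intermediate
16 | (1R,4R,5S,6S,8R,9S)-8,9-epoxy-6-hydroxydaucan-4-yl 4-hydroxy-3-methoxybenzoate (CNP0315707.1) | COc1cc(C(=O)O[C@@]2(C(C)C)CC[C@]3(C)C[C@@H]4O[C@]4(C)C[C@H](O)[C@H]32)ccc1O | target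

**Step count and risks**
Total steps: 8. Longest linear sequence: 7 steps (1 → 2 → 4 → 6 → 9 → 14 → 15 → 16); step 5 is the one‑step side branch.

The three steps most likely to fail:

Step 6. The cascade is new; it can lose to elimination of the C11 cation, epoxide-to-ketone rearrangement, triflate opening, or a slow trans annulation. The fallback separates ring closure from the acyloxy relay. It sets out from 9: SnCl4 in CH2Cl2 at −78 °C gives a chloride‑terminated epoxide–olefin cyclisation to (1R,5S,6S)-11-chlorodauc-8-en-6-ol F1. Acylation of its hydroxyl with 11 (pyridine, DMAP) gives (1R,5S,6S)-11-chlorodauc-8-en-6-yl 4-(acetyloxy)-3-methoxybenzoate F2. AgOTf with the hindered pyridine at −78 °C then abstracts chloride without free acid; the C11 cation takes the same 1,2‑hydride shift and is trapped by the ester. This comes back to the route at 13, which is hydrolysed to 14 as in step 6.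

Step 2. HBr may be lost toward the methyl or methylene instead of the ring carbon, and the enol‑ether geometry may scramble. The fallback sets out from 2: KOtBu in THF deliberately makes the less substituted alkene, (5S)-5-ethenyl-5-methyl-2-(6-methylhepta-1,5-dien-2-yl)oxolane F3. This allylic ether is isomerised into conjugation with oxygen by a ruthenium hydride (RuHCl(CO)(PPh3)3, toluene, 80 °C). This comes back to the route at 3, which is heated to 4; any E/Z leakage is again removed at step 4.

Step 4. CBS reduction of the hindered α‑bromo ketone may be slow or face‑unselective for one bromide epimer, and the cis‑bromohydrin may not converge. The fallback sets out from 4: the lithium enolate is hydroxylated with an enantiopure (camphorsulfonyl)oxaziridine (enantiomer chosen for the 7R alcohol) to give (2R,7R)-7-hydroxy-2,5-dimethyl-2-(4-methylpent-3-en-1-yl)cyclohept-4-en-1-one F4. Hydroxyl‑directed reduction with Me4NBH(OAc)3 delivers hydride from the hydroxyl face and gives the trans‑diol (1R,2R,7R)-4,7-dimethyl-7-(4-methylpent-3-en-1-yl)cyclohept-4-ene-1,2-diol F5. Mitsunobu cyclodehydration (PPh3, DIAD) activates the less hindered hydroxyl and closes with inversion. This comes back to the route at 9.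

Further compounds
F1 | step 6 | (1R,5S,6S)-11-chlorodauc-8-en-6-ol (C4 epimers) | CC(C)(Cl)C2CC[C@]3(C)CC=C(C)C[C@H](O)[C@H]32
F2 | step 6 | (1R,5S,6S)-11-chlorodauc-8-en-6-yl 4-(acetyloxy)-3-methoxybenzoate (C4 epimers) | CC(C)(Cl)C2CC[C@]3(C)CC=C(C)C[C@H](OC(=O)c4ccc(OC(C)=O)c(OC)c4)[C@H]32
F3 | step 2 | (5S)-5-ethenyl-5-methyl-2-(6-methylhepta-1,5-dien-2-yl)oxolane (C2 epimers) | C=C[C@]1(C)CCC(O1)C(=C)CCC=C(C)C
F4 | step 4 | (2R,7R)-7-hydroxy-2,5-dimethyl-2-(4-methylpent-3-en-1-yl)cyclohept-4-en-1-one | O=C1[C@H](O)CC(C)=CC[C@@]1(C)CCC=C(C)C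
F5 | step 4 | (1R,2R,7R)-4,7-dimethyl-7-(4-methylpent-3-en-1-yl)cyclohept-4-ene-1,2-diol | O[C@H]1[C@H](O)CC(C)=CC[C@@]1(C)CCC=C(C)C
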